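Ring A' (C1' CH2 bridge, C2'–OH, C3' acyl, C4'–OH, C5'–CH3, C6'–OCH3) carries three oxygens in 1,3,5 relation that must stay distinguishable beside adjacent methyl and methylene carbons; the plan rests on this ring. The target has no stereocentre.
Last disconnection: the C3'–C(=O) bond, made by Fries shift of a C4'–O ester of 3-(4-hydroxyphenyl)propanoic acid to the only unsubstituted carbon of ring A'.
Key disconnection: ring A' is built from a 3-benzyloxycyclobutenone bearing the flavonol–CH2 group at C2 and 1-methoxypropyne (bonds C4'–C5', C6'–C1', C3'–C4'); only C3'–H is left open.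
The cyclobutenone comes from dichloroketene and a benzyl ynol ether, itself from Negishi coupling of an 8-(bromomethyl)flavonol with a benzyloxyethynylzinc reagent; the bromide comes from kaempferide by benzylation, C8 iodination and hydroxymethylation.
Ring order: the flavonol rings A, B, C and the 4-hydroxyphenyl ring are bought; ring A' is the only ring formed.

Key step: step 10

Remark: ring A' is numbered from the bridge carbon as above; the flavonol keeps the usual chromenone numbers; Fl stands for the 3,5,7-tris(benzyloxy)-2-(4-methoxyphenyl)-4-oxo-4H-chromen-8-yl group.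
Remark: the C2' oxygen is carried as a benzyl ether. A simple alkyl ether there would end ortho to a ketone already chelated by the C4' hydroxyl, so chelation-assisted cleavage beside the two methyl ethers could not be relied on; benzyl leaves by hydrogenolysis with the flavonol protecting groups.
Remark: the benzyl ethers are removed before the Fries step, because strong Lewis acids cleave and scatter benzyl groups. 3-[4-(Benzyloxy)phenyl]propanoic acid is taken as a purchased compound.

Step 1
Reactants: 1 kaempferide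
Product: 2 3,5,7-tris(benzyloxy)-2-(4-methoxyphenyl)-4H-chromen-4-one
Conditions: BnBr (5 equiv), K2CO3 (5 equiv), Bu4NI (cat.), DMF, 80 °C
Reagents that add atoms: benzyl bromide, BrCc1ccccc1
Why: Williamson etherification of the three hydroxyls; the chelated 5-OH reacts last, hence excess bromide, iodide catalysis and heat.

Step 2
Reactants: 2 3,5,7-tris(benzyloxy)-2-(4-methoxyphenyl)-4H-chromen-4-one
Product: 3 3,5,7-tris(benzyloxy)-8-iodo-2-(4-methoxyphenyl)-4H-chromen-4-one
Conditions: NIS (1.05 equiv), TFA (cat.), MeCN/CH2Cl2, 0 °C to rt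
Reagents that add atoms: N-iodosuccinimide, O=C1CCC(=O)N1I
Why: Electrophilic aromatic iodination of the most electron-rich ring; in fully etherified 5,7-dioxygenated flavones C8 (between the C7 ether and the ring oxygen) should be attacked in preference to C6, which is flanked by two benzyloxy groups.

Step 3
Reactants: 3 3,5,7-tris(benzyloxy)-8-iodo-2-(4-methoxyphenyl)-4H-chromen-4-one
Product: 4 3,5,7-tris(benzyloxy)-8-(hydroxymethyl)-2-(4-methoxyphenyl)-4H-chromen-4-one
Conditions: Bu3SnCH2OH (1.5 equiv), Pd(PPh3)4 (5 mol %), 1,4-dioxane, 100 °C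
Reagents that add atoms: (tributylstannyl)methanol, CCCC[Sn](CCCC)(CCCC)CO
Why: Stille coupling transfers the hydroxymethyl group to the aryl iodide under neutral conditions that leave the flavone carbonyl and the benzyl ethers alone.

Step 4
Reactants: 4 3,5,7-tris(benzyloxy)-8-(hydroxymethyl)-2-(4-methoxyphenyl)-4H-chromen-4-one
Product: 5 3,5,7-tris(benzyloxy)-8-(bromomethyl)-2-(4-methoxyphenyl)-4H-chromen-4-one
Conditions: CBr4, PPh3, CH2Cl2, 0 °C; used crude at once
Reagents that add atoms: carbon tetrabromide, BrC(Br)(Br)Br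
Why: Appel bromination of a primary benzylic alcohol under neutral conditions; the electron-rich bromide is not stored.

Step 5
Reactants: 6 benzyl alcohol; 7 trichloroethylene
Product: 8 (E)-benzyl 1,2-dichlorovinyl ether
Conditions: KH, THF, 0 °C; then Cl2C=CHCl, −50 °C to rt
Reagents that add atoms: none
Why: The alkoxide dehydrochlorinates trichloroethylene to dichloroacetylene and adds to it; anti addition and protonation should give the E dichlorovinyl ether (known alkoxide/trichloroethylene route to ynol ether precursors).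

Step 6
Reactants: 5 3,5,7-tris(benzyloxy)-8-(bromomethyl)-2-(4-methoxyphenyl)-4H-chromen-4-one; 8 (E)-benzyl 1,2-dichlorovinyl ether
Product: 11 3,5,7-tris(benzyloxy)-8-[3-(benzyloxy)prop-2-yn-1-yl]-2-(4-methoxyphenyl)-4H-chromen-4-one, via lithium benzyloxyacetylide 9 (not isolated), via benzyloxyethynylzinc bromide 10 (not isolated)
Conditions: 8 (1.5 equiv), n-BuLi (2.2 equiv per 8), THF, −78 to −40 °C; ZnBr2, −40 to 0 °C; then 5, PdCl2(DPEphos) (5 mol %; DPEphos = bis[2-(diphenylphosphino)phenyl] ether), 0 °C to rt; product kept cold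
Reagents that add atoms: none
Why: n-BuLi effects dehydrochlorination and Cl/Li exchange to the lithium alkoxyacetylide, zinc makes it too mild to add to the flavone carbonyl, and Negishi coupling of the alkynylzinc with the benzylic bromide forms the CH2–C(sp) bond.

Step 7
Reactants: 11 3,5,7-tris(benzyloxy)-8-[3-(benzyloxy)prop-2-yn-1-yl]-2-(4-methoxyphenyl)-4H-chromen-4-one
Product: 12 3-(benzyloxy)-4,4-dichloro-2-(Fl-methyl)cyclobut-2-en-1-one
Conditions: Cl2CHCOCl (slow addition), Et3N, Et2O, 0 °C to rt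
Reagents that add atoms: dichloroacetyl chloride, ClC(Cl)C(Cl)=O
Why: [2+2] cycloaddition of dichloroketene with the electron-rich ynol ether; the alkyne carbon remote from oxygen bonds to the ketene carbonyl carbon, so the Fl–CH2 group sits at C2 next to C=O and the benzyloxy group at C3.

Step 8
Reactants: 12 3-(benzyloxy)-4,4-dichloro-2-(Fl-methyl)cyclobut-2-en-1-one
Product: 13 3-(benzyloxy)-2-(Fl-methyl)cyclobut-2-en-1-one
Conditions: Zn dust, AcOH, TMEDA, EtOH, 0 °C to rt
Reagents that add atoms: none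
Why: Zinc reduction of the α,α-dichloro ketone removes both chlorines by way of zinc enolates, and the amine buffer keeps the vinylogous ester from hydrolysis.

Step 9
Reactants: 14 2-chloro-1,1-dimethoxyethane
Product: 16 1-methoxyprop-1-yne, via sodium methoxyacetylide 15 (not isolated)
Conditions: NaNH2 (3 equiv), liquid NH3, −33 °C; then MeI, −33 °C; aqueous work-up, distillation
Reagents that add atoms: iodomethane, CI
Why: Twofold elimination (methanol, then HCl) and deprotonation give the alkoxyacetylide in liquid ammonia, which is C-methylated by iodomethane (known alkoxyalkyne synthesis from chloroacetals).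

Step 10
Reactants: 13 3-(benzyloxy)-2-(Fl-methyl)cyclobut-2-en-1-one; 16 1-methoxyprop-1-yne
Product: 21 8-{[2-(benzyloxy)-4-hydroxy-6-methoxy-5-methylphenyl]methyl}-3,5,7-tris(benzyloxy)-2-(4-methoxyphenyl)-4H-chromen-4-one, via vinylketene 17 (not isolated), via vinylcyclobutenone 18 (not isolated), via dienylketene 19 (not isolated), via cyclohexadienone 20 (not isolated)
Conditions: 16 (3 equiv), degassed toluene, sealed tube, 120 °C; then K2CO3, MeOH, rt
Reagents that add atoms: none
Why: Thermal 4π electrocyclic opening of 13 gives the (1-benzyloxyvinyl)ketene 17, whose ketene C=C adds 16 in a [2+2] cycloaddition to give 18; 4π opening of 18 gives dienylketene 19, and 6π electrocyclisation to dienone 20 followed by tautomerisation delivers the phenol. The closest known reaction type is the Danheiser benzannulation of cyclobutenones with alkoxyalkynes, and alkoxy-substituted cyclobutenones are known to open thermally to vinylketenes, though the donor group at C3 should make 13 open more slowly than alkylcyclobutenones. Ring A' closes by a thermal six-electron disrotatory electrocyclisation in which the ketene carbon (C4') bonds to the terminal CH2 (C3'); the bonds C4'–C5' and C6'–C1' come from the [2+2] step. No stereocentre remains, since the quaternary carbon of 18 becomes sp2 on ring opening. The step needs complete regiocontrol in the [2+2] addition, and the polarity of the ynol ether secures it: its methyl-bearing carbon is the nucleophile and bonds to the ketene carbonyl carbon, so CH3 lies between the new OH and the OCH3. The benzylated flavonol has no acidic or nucleophilic site and should survive the neutral thermolysis, and the basic methanolysis returns any product phenol that was O-acylated by the vinylketene.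

Step 11
Reactants: 21 8-{[2-(benzyloxy)-4-hydroxy-6-methoxy-5-methylphenyl]methyl}-3,5,7-tris(benzyloxy)-2-(4-methoxyphenyl)-4H-chromen-4-one; 22 3-[4-(benzyloxy)phenyl]propanoic acid
Product: 23 5-(benzyloxy)-3-methoxy-2-methyl-4-(Fl-methyl)phenyl 3-[4-(benzyloxy)phenyl]propanoate
Conditions: DCC, DMAP (cat.), CH2Cl2, rt
Reagents that add atoms: none
Why: Steglich esterification of the only free hydroxyl (C4'–OH) places the acyl group on the oxygen next to C3'.

Step 12
Reactants: 23 5-(benzyloxy)-3-methoxy-2-methyl-4-(Fl-methyl)phenyl 3-[4-(benzyloxy)phenyl]propanoate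
Product: 24 5-hydroxy-3-methoxy-2-methyl-4-{[3,5,7-trihydroxy-2-(4-methoxyphenyl)-4-oxo-4H-chromen-8-yl]methyl}phenyl 3-(4-hydroxyphenyl)propanoate
Conditions: H2 (1 atm), 10% Pd/C, THF/EtOAc, rt
Reagents that add atoms: none
Why: Catalytic hydrogenolysis should cleave all five benzyl ethers, while the aryl ester, the methyl ethers, the diarylmethane and the tetrasubstituted flavonol double bond are inert.

Step 13
Reactants: 24 5-hydroxy-3-methoxy-2-methyl-4-{[3,5,7-trihydroxy-2-(4-methoxyphenyl)-4-oxo-4H-chromen-8-yl]methyl}phenyl 3-(4-hydroxyphenyl)propanoate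
Product: 25 4'''-hydroxytrianguletin
Conditions: BF3·OEt2 (excess), 1,4-dioxane, 70 °C; then aqueous MeOH, 50 °C
Reagents that add atoms: none
Why: Fries rearrangement moves the acyl group from O4' to C3', the only free carbon of ring A' and ortho to both O2' and O4'; the product should be held as the boron chelate of the di-ortho-hydroxy ketone (released on aqueous work-up), ring A of the flavonol is deactivated by boron chelation of its 4-oxo/5-hydroxy unit, and BF3 does not cleave the methyl ethers.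

Compound list
1 | kaempferide | COc1ccc(cc1)-c1oc2cc(O)cc(O)c2c(=O)c1O | starting material
2 | 3,5,7-tris(benzyloxy)-2-(4-methoxyphenyl)-4H-chromen-4-one | COc1ccc(cc1)-c1oc2cc(OCc3ccccc3)cc(OCc3ccccc3)c2c(=O)c1OCc1ccccc1 | intermediate
3 | 3,5,7-tris(benzyloxy)-8-iodo-2-(4-methoxyphenyl)-4H-chromen-4-one | COc1ccc(cc1)-c1oc2c(I)c(OCc3ccccc3)cc(OCc3ccccc3)c2c(=O)c1OCc1ccccc1 | intermediate
4 | 3,5,7-tris(benzyloxy)-8-(hydroxymethyl)-2-(4-methoxyphenyl)-4H-chromen-4-one | COc1ccc(cc1)-c1oc2c(CO)c(OCc3ccccc3)cc(OCc3ccccc3)c2c(=O)c1OCc1ccccc1 | intermediate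
5 | 3,5,7-tris(benzyloxy)-8-(bromomethyl)-2-(4-methoxyphenyl)-4H-chromen-4-one | COc1ccc(cc1)-c1oc2c(CBr)c(OCc3ccccc3)cc(OCc3ccccc3)c2c(=O)c1OCc1ccccc1 | intermediate
6 | benzyl alcohol | OCc1ccccc1 | starting material
7 | trichloroethylene | ClC=C(Cl)Cl | starting material
8 | (E)-benzyl 1,2-dichlorovinyl ether | Cl/C=C(/Cl)OCc1ccccc1 | intermediate
9 | lithium benzyloxyacetylide | [Li]C#COCc1ccccc1 | intermediate
10 | (benzyloxyethynyl)zinc bromide | Br[Zn]C#COCc1ccccc1 | intermediate
11 | 3,5,7-tris(benzyloxy)-8-[3-(benzyloxy)prop-2-yn-1-yl]-2-(4-methoxyphenyl)-4H-chromen-4-one | COc1ccc(cc1)-c1oc2c(CC#COCc3ccccc3)c(OCc3ccccc3)cc(OCc3ccccc3)c2c(=O)c1OCc1ccccc1 | intermediate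
12 | 3-(benzyloxy)-4,4-dichloro-2-(Fl-methyl)cyclobut-2-en-1-one | COc1ccc(cc1)-c1oc2c(CC3=C(OCc4ccccc4)C(Cl)(Cl)C3=O)c(OCc3ccccc3)cc(OCc3ccccc3)c2c(=O)c1OCc1ccccc1 | intermediate
13 | 3-(benzyloxy)-2-(Fl-methyl)cyclobut-2-en-1-one | COc1ccc(cc1)-c1oc2c(CC3=C(OCc4ccccc4)CC3=O)c(OCc3ccccc3)cc(OCc3ccccc3)c2c(=O)c1OCc1ccccc1 | intermediate
14 | 2-chloro-1,1-dimethoxyethane | COC(CCl)OC | starting material
15 | sodium methoxyacetylide | [Na+].[C-]#COC | intermediate
16 | 1-methoxyprop-1-yne | CC#COC | intermediate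
17 | 3-(benzyloxy)-2-(Fl-methyl)buta-1,3-dien-1-one (vinylketene) | COc1ccc(cc1)-c1oc2c(CC(=C=O)C(=C)OCc3ccccc3)c(OCc3ccccc3)cc(OCc3ccccc3)c2c(=O)c1OCc1ccccc1 | intermediate
18 | 4-[1-(benzyloxy)ethenyl]-3-methoxy-2-methyl-4-(Fl-methyl)cyclobut-2-en-1-one (racemic) | COc1ccc(cc1)-c1oc2c(CC3(C(=C)OCc4ccccc4)C(OC)=C(C)C3=O)c(OCc3ccccc3)cc(OCc3ccccc3)c2c(=O)c1OCc1ccccc1 | intermediate
19 | 5-(benzyloxy)-3-methoxy-2-methyl-4-(Fl-methyl)hexa-1,3,5-trien-1-one, ketene and vinyl groups cis on the C3=C4 bond | COc1ccc(cc1)-c1oc2c(C/C(C(=C)OCc3ccccc3)=C(\OC)C(C)=C=O)c(OCc3ccccc3)cc(OCc3ccccc3)c2c(=O)c1OCc1ccccc1 | intermediate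
20 | 5-(benzyloxy)-3-methoxy-2-methyl-4-(Fl-methyl)cyclohexa-2,4-dien-1-one | COc1ccc(cc1)-c1oc2c(CC3=C(OCc4ccccc4)CC(=O)C(C)=C3OC)c(OCc3ccccc3)cc(OCc3ccccc3)c2c(=O)c1OCc1ccccc1 | intermediate
21 | 8-{[2-(benzyloxy)-4-hydroxy-6-methoxy-5-methylphenyl]methyl}-3,5,7-tris(benzyloxy)-2-(4-methoxyphenyl)-4H-chromen-4-one | COc1ccc(cc1)-c1oc2c(Cc3c(OCc4ccccc4)cc(O)c(C)c3OC)c(OCc3ccccc3)cc(OCc3ccccc3)c2c(=O)c1OCc1ccccc1 | intermediate
22 | 3-[4-(benzyloxy)phenyl]propanoic acid | OC(=O)CCc1ccc(OCc2ccccc2)cc1 | starting material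
23 | 5-(benzyloxy)-3-methoxy-2-methyl-4-(Fl-methyl)phenyl 3-[4-(benzyloxy)phenyl]propanoate | COc1ccc(cc1)-c1oc2c(Cc3c(OCc4ccccc4)cc(OC(=O)CCc4ccc(OCc5ccccc5)cc4)c(C)c3OC)c(OCc3ccccc3)cc(OCc3ccccc3)c2c(=O)c1OCc1ccccc1 | intermediate
24 | 5-hydroxy-3-methoxy-2-methyl-4-{[3,5,7-trihydroxy-2-(4-methoxyphenyl)-4-oxo-4H-chromen-8-yl]methyl}phenyl 3-(4-hydroxyphenyl)propanoate | COc1ccc(cc1)-c1oc2c(Cc3c(O)cc(OC(=O)CCc4ccc(O)cc4)c(C)c3OC)c(O)cc(O)c2c(=O)c1O | intermediate
25 | 4'''-hydroxytrianguletin, 8-{[2,4-dihydroxy-3-[3-(4-hydroxyphenyl)propanoyl]-6-methoxy-5-methylphenyl]methyl}-3,5,7-trihydroxy-2-(4-methoxyphenyl)-4H-chromen-4-one | COc1ccc(cc1)-c1oc2c(Cc3c(O)c(C(=O)CCc4ccc(O)cc4)c(O)c(C)c3OC)c(O)cc(O)c2c(=O)c1O | target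

Total step count: 13. Longest linear sequence: 11 steps from kaempferide 1 (steps 1–4, 6–8, 10–13); steps 5 and 9 make the two small partners.

Steps most likely to fail

Step 10. The alkoxy-stabilised cyclobutenone may open too slowly; at the temperature then needed, the vinylketene may dimerise or be trapped by the product phenol, and the ynol ether may oligomerise before ring A' forms. The fallback gives up ring construction and joins a finished ring A' to the flavonol; it sets out from alcohol 4 and comes back at 25. 2,4,6-Trihydroxytoluene is C-acylated with 3-(4-hydroxyphenyl)propanoic acid in BF3·OEt2 at 80 °C to give 3-(4-hydroxyphenyl)-1-(2,4,6-trihydroxy-3-methylphenyl)propan-1-one F1. Its most acidic, non-chelated hydroxyl (para to the ketone) is methylated with Me2SO4 (1 equiv) and K2CO3 in acetone to give 1-(2,6-dihydroxy-4-methoxy-3-methylphenyl)-3-(4-hydroxyphenyl)propan-1-one F2. Acid-catalysed Friedel–Crafts benzylation of the single free carbon of its phloroglucinol ring with alcohol 4 (TsOH cat., 1,4-dioxane, 40 °C) should give 3,5,7-tris(benzyloxy)-8-{[2,4-dihydroxy-3-[3-(4-hydroxyphenyl)propanoyl]-6-methoxy-5-methylphenyl]methyl}-2-(4-methoxyphenyl)-4H-chromen-4-one F3, and hydrogenolysis (H2, Pd/C) gives 25. Its weak point is the selectivity of the single O-methylation.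

Step 13. At 70 °C under a Lewis acid the acylium ion may leave the ester and attack ring A' at C1' (ipso), which would cleave the CH2 bridge, or the acyl group may scatter over the other phenolic sites. The fallback places the acyl group by direct C-acylation of a fully etherified ring at room temperature and ends with hydrogenolysis; it sets out from 21 and comes back at 25. O-Benzylation of 21 (BnBr, K2CO3, DMF) gives 8-{[2,4-bis(benzyloxy)-6-methoxy-5-methylphenyl]methyl}-3,5,7-tris(benzyloxy)-2-(4-methoxyphenyl)-4H-chromen-4-one F4. Acid 22 and trifluoroacetic anhydride give in the flask 3-[4-(benzyloxy)phenyl]propanoic trifluoroacetic anhydride F5, which should acylate the only free carbon (C3') of F4 in CH2Cl2 at rt to give 8-{[2,4-bis(benzyloxy)-3-{3-[4-(benzyloxy)phenyl]propanoyl}-6-methoxy-5-methylphenyl]methyl}-3,5,7-tris(benzyloxy)-2-(4-methoxyphenyl)-4H-chromen-4-one F6. Hydrogenolysis of the six benzyl ethers (H2, Pd/C) gives 25.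

Step 6. The benzyl alkynyl ether may be lost by sigmatropic rearrangement on warming, or by benzylic lithiation and Wittig-type rearrangement during metalation. The fallback carries the robust ethyl ynol ether through the ketene steps and introduces the benzyl group at the cyclobutenone stage; it sets out from 5 and comes back at 13. Ethoxyacetylene and n-BuLi give lithium ethoxyacetylide F7, and ZnBr2 converts it to (ethoxyethynyl)zinc bromide F8. The same Negishi coupling with 5 gives 3,5,7-tris(benzyloxy)-8-(3-ethoxyprop-2-yn-1-yl)-2-(4-methoxyphenyl)-4H-chromen-4-one F9. Dichloroketene addition gives 4,4-dichloro-3-ethoxy-2-(Fl-methyl)cyclobut-2-en-1-one F10, and Zn/AcOH/TMEDA gives 3-ethoxy-2-(Fl-methyl)cyclobut-2-en-1-one F11. Acid-catalysed exchange of the vinylogous ester alkoxy group with benzyl alcohol (TsOH cat., toluene, 40 °C, ethanol removed under reduced pressure) then gives 13.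

Further compounds
F1 | step 10 | 3-(4-hydroxyphenyl)-1-(2,4,6-trihydroxy-3-methylphenyl)propan-1-one | Cc1c(O)cc(O)c(C(=O)CCc2ccc(O)cc2)c1O
F2 | step 10 | 1-(2,6-dihydroxy-4-methoxy-3-methylphenyl)-3-(4-hydroxyphenyl)propan-1-one | COc1cc(O)c(C(=O)CCc2ccc(O)cc2)c(O)c1C
F3 | step 10 | 3,5,7-tris(benzyloxy)-8-{[2,4-dihydroxy-3-[3-(4-hydroxyphenyl)propanoyl]-6-methoxy-5-methylphenyl]methyl}-2-(4-methoxyphenyl)-4H-chromen-4-one | COc1ccc(cc1)-c1oc2c(Cc3c(O)c(C(=O)CCc4ccc(O)cc4)c(O)c(C)c3OC)c(OCc3ccccc3)cc(OCc3ccccc3)c2c(=O)c1OCc1ccccc1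
F4 | step 13 | 8-{[2,4-bis(benzyloxy)-6-methoxy-5-methylphenyl]methyl}-3,5,7-tris(benzyloxy)-2-(4-methoxyphenyl)-4H-chromen-4-one | COc1ccc(cc1)-c1oc2c(Cc3c(OCc4ccccc4)cc(OCc4ccccc4)c(C)c3OC)c(OCc3ccccc3)cc(OCc3ccccc3)c2c(=O)c1OCc1ccccc1
F5 | step 13 | 3-[4-(benzyloxy)phenyl]propanoic trifluoroacetic anhydride | O=C(CCc1ccc(OCc2ccccc2)cc1)OC(=O)C(F)(F)F
F6 | step 13 | 8-{[2,4-bis(benzyloxy)-3-{3-[4-(benzyloxy)phenyl]propanoyl}-6-methoxy-5-methylphenyl]methyl}-3,5,7-tris(benzyloxy)-2-(4-methoxyphenyl)-4H-chromen-4-one | COc1ccc(cc1)-c1oc2c(Cc3c(OCc4ccccc4)c(C(=O)CCc4ccc(OCc5ccccc5)cc4)c(OCc4ccccc4)c(C)c3OC)c(OCc3ccccc3)cc(OCc3ccccc3)c2c(=O)c1OCc1ccccc1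
F7 | step 6 | lithium ethoxyacetylide | [Li]C#COCC
F8 | step 6 | (ethoxyethynyl)zinc bromide | CCOC#C[Zn]Br
F9 | step 6 | 3,5,7-tris(benzyloxy)-8-(3-ethoxyprop-2-yn-1-yl)-2-(4-methoxyphenyl)-4H-chromen-4-one | COc1ccc(cc1)-c1oc2c(CC#COCC)c(OCc3ccccc3)cc(OCc3ccccc3)c2c(=O)c1OCc1ccccc1
F10 | step 6 | 4,4-dichloro-3-ethoxy-2-(Fl-methyl)cyclobut-2-en-1-one | COc1ccc(cc1)-c1oc2c(CC3=C(OCC)C(Cl)(Cl)C3=O)c(OCc3ccccc3)cc(OCc3ccccc3)c2c(=O)c1OCc1ccccc1
F11 | step 6 | 3-ethoxy-2-(Fl-methyl)cyclobut-2-en-1-one | COc1ccc(cc1)-c1oc2c(CC3=C(OCC)CC3=O)c(OCc3ccccc3)cc(OCc3ccccc3)c2c(=O)c1OCc1ccccc1
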